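**Strategy.** Everything rests on cutting the four C–CH3 bonds at the two gem-dimethyl carbons. These carbons, C3 of each six-membered ring (counting from the acyl-bearing C1) and flanked by the oxygenated C2 and C4, are the only sp3 ring atoms, so each ring is a phloroglucinol ketone dearomatised by double methylation at a single carbon. One operation, exhaustive C-methylation with iodomethane and NaOMe, installs all four methyl groups and turns both benzene rings into cyclohexadienone β-triketones; no ring is formed. The precursor is the unsymmetrical hexahydroxy diarylmethane in which a butanoyl- and a propanoylphloroglucinol are joined through CH2 and each keeps one unsubstituted ring carbon; it comes from a Mannich salt by quinone methide capture.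

Key step: step 3

Remark: the target is written as one of several equivalent enol tautomers of its two β-triketone rings and has no stereocentre; in each ring C1 carries the acyl group, C3 is the CMe2 carbon (a C–H in the arene) and C5 carries the bridging CH2.

**Step 1**
Reactants: 1 1-(2,4,6-trihydroxyphenyl)propan-1-one (flopropione); 2 N,N-dimethylmethylideneammonium iodide (Eschenmoser's salt)
Product: 3 dimethyl[(2,4,6-trihydroxy-3-propanoylphenyl)methyl]ammonium iodide
Conditions: 2 (0.95 equiv, in portions), MeCN, 0 °C to rt, no added base; Et2O, filtration of the salt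
Reagents that add atoms: N,N-dimethylmethylideneammonium iodide (2), C[N+](C)=C.[I-]
Why: Mannich reaction with a preformed iminium ion at one of the two equivalent free ring carbons of the strongly nucleophilic phloroglucinol ketone; without base the product should separate as its ammonium iodide, which is deactivated toward a second aminomethylation and cannot yet lose dimethylamine.

**Step 2**
Reactants: 3 dimethyl[(2,4,6-trihydroxy-3-propanoylphenyl)methyl]ammonium iodide; 4 1-(2,4,6-trihydroxyphenyl)butan-1-one
Product: 7 1-[2,4,6-trihydroxy-3-[(2,4,6-trihydroxy-3-propanoylphenyl)methyl]phenyl]butan-1-one, via Mannich free base 5 (not isolated), via ortho-quinone methide 6 (not isolated)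
Conditions: 4 (3 equiv), NaOAc (1.1 equiv), DMF, 60 °C, Ar, 3 added in portions; dilute HCl work-up, chromatography (excess 4 recovered)
Reagents that add atoms: 1-(2,4,6-trihydroxyphenyl)butan-1-one (4), CCCC(=O)c1c(O)cc(O)cc1O
Why: Acetate frees the amine, which on warming eliminates dimethylamine to the ortho-quinone methide; this is captured at a free ring carbon of 4 by Michael-type (Friedel–Crafts) C-alkylation and tautomerisation restores both arenes, while the excess of 4 and the slow supply of 3 should suppress a second alkylation and self-capture.

**Step 3**
Reactants: 7 1-[2,4,6-trihydroxy-3-[(2,4,6-trihydroxy-3-propanoylphenyl)methyl]phenyl]butan-1-one; 8 iodomethane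
Product: 11 2-butanoyl-6-[(2,4-dihydroxy-3,3-dimethyl-6-oxo-5-propanoylcyclohexa-1,4-dien-1-yl)methyl]-3,5-dihydroxy-4,4-dimethylcyclohexa-2,5-dien-1-one (target), via half-methylated diarylmethane 9 (not isolated), via target disodium salt 10 (not isolated)
Conditions: NaOMe (6.5 equiv), MeI (4.2 equiv, in portions), degassed MeOH, 0 °C to rt, Ar; then 1 M HCl, crystallisation
Reagents that add atoms: iodomethane (8), CI
Why: Each ring, as its polyphenoxide in methanol, attacks iodomethane through C3 (SN2), the resulting dienone tautomerises back to the phenol (a stage represented by 9), and a second SN2 at the same carbon gives the 4,4-dimethylcyclohexadienone, which can no longer aromatise and rests as the delocalised, weakly nucleophilic β-triketone anion (10) until acidification. The closest known reaction type is the dearomative gem-dimethylation of acylphloroglucinols to acylfilicinic acids with MeI and NaOMe, run here on both rings of a methylene-bridged dimer. No ring is closed and no stereocentre is created. The step needs C- over O-methylation, which the hydrogen-bonded phenoxide oxygens in methanol and the soft electrophile should favour. It also needs attack at C3 and not at the bridge-bearing C5: C3 is the only unsubstituted ring carbon for the first methylation, and for the second a methyl-bearing carbon is far less hindered than one carrying the bulky arylmethyl group. Six equivalents of base cover the four protons released and keep both product rings ionised, while near-stoichiometric iodomethane and low temperature should hold back over-methylation and base-induced exchange of the methylene bridge.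

**Compound list**

1 | 1-(2,4,6-trihydroxyphenyl)propan-1-one (flopropione) | CCC(=O)c1c(O)cc(O)cc1O | starting material
2 | N,N-dimethylmethylideneammonium iodide (Eschenmoser's salt) | C[N+](C)=C.[I-] | starting material
3 | dimethyl[(2,4,6-trihydroxy-3-propanoylphenyl)methyl]ammonium iodide | CCC(=O)c1c(O)cc(O)c(C[NH+](C)C)c1O.[I-] | intermediate
4 | 1-(2,4,6-trihydroxyphenyl)butan-1-one | CCCC(=O)c1c(O)cc(O)cc1O | starting material
5 | 1-[3-[(dimethylamino)methyl]-2,4,6-trihydroxyphenyl]propan-1-one | CCC(=O)c1c(O)cc(O)c(CN(C)C)c1O | intermediate
6 | 3,5-dihydroxy-6-methylidene-2-propanoylcyclohexa-2,4-dien-1-one (ortho-quinone methide) | CCC(=O)C1=C(O)C=C(O)C(=C)C1=O | intermediate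
7 | 1-[2,4,6-trihydroxy-3-[(2,4,6-trihydroxy-3-propanoylphenyl)methyl]phenyl]butan-1-one | CCCC(=O)c1c(O)cc(O)c(Cc2c(O)cc(O)c(C(=O)CC)c2O)c1O | intermediate
8 | iodomethane | CI | starting material
9 | 1-[2,4,6-trihydroxy-3-methyl-5-[(2,4,6-trihydroxy-3-methyl-5-propanoylphenyl)methyl]phenyl]butan-1-one | CCCC(=O)c1c(O)c(C)c(O)c(Cc2c(O)c(C)c(O)c(C(=O)CC)c2O)c1O | intermediate
10 | disodium salt of 11 (each ring ionised at the C4 enol oxygen) | CCCC(=O)C1=C(O)C(C)(C)C([O-])=C(CC2=C([O-])C(C)(C)C(O)=C(C(=O)CC)C2=O)C1=O.[Na+].[Na+] | intermediate
11 | 2-butanoyl-6-[(2,4-dihydroxy-3,3-dimethyl-6-oxo-5-propanoylcyclohexa-1,4-dien-1-yl)methyl]-3,5-dihydroxy-4,4-dimethylcyclohexa-2,5-dien-1-one | CCCC(=O)C1=C(O)C(C)(C)C(O)=C(CC2=C(O)C(C)(C)C(O)=C(C(=O)CC)C2=O)C1=O | target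

**Step count and risks**

Total step count: 3. Longest linear sequence: 3 steps (1 → 3 → 7 → 11).

Steps most likely to fail:

1. Step 3. Part of the methylation may go to oxygen or to the bridge-bearing carbon C5, the methyl groups may distribute unevenly over the two rings, and the alkaline medium may cleave and re-form the methylene bridge, exchanging the two acyl halves. The fallback sets out from 1 and 4 and comes back at 11, placing the methyl groups before the bridge. Each ketone would be gem-dimethylated on its own with NaOMe and iodomethane 8 in MeOH. This should give 3,5-dihydroxy-4,4-dimethyl-2-propanoylcyclohexa-2,5-dien-1-one F1 and 2-butanoyl-3,5-dihydroxy-4,4-dimethylcyclohexa-2,5-dien-1-one F2, each left with a single free ring carbon. F1 would be aminomethylated with aqueous formaldehyde and dimethylamine in EtOH to 2-[(dimethylamino)methyl]-3,5-dihydroxy-4,4-dimethyl-6-propanoylcyclohexa-2,5-dien-1-one F3. Warming F3 with F2 in dioxane should expel dimethylamine to 5-hydroxy-6,6-dimethyl-2-methylidene-4-propanoylcyclohex-4-ene-1,3-dione F4, whose capture by F2 gives 11.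

2. Step 2. The quinone methide may be captured by the wrong partner (the product, which still has free ring carbons, or the Mannich base itself), and at the temperature needed for amine loss the bridge may exchange to give symmetric dimers. The fallback sets out from 3 and comes back at 7, generating the quinone methide cold from a better leaving group. Free base 5, released from 3 with aqueous NaHCO3, would be N-methylated with iodomethane 8 in acetone without added base to trimethyl[(2,4,6-trihydroxy-3-propanoylphenyl)methyl]ammonium iodide F5. F5 would be added slowly to 4 (3 equiv) and NaOMe in MeOH at 0 °C, where loss of trimethylamine should give 6 and the phenoxide of 4 should capture it to give 7.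

3. Step 1. A second aminomethylation at the remaining free ring carbon, or early loss of dimethylamine followed by self-condensation, may erode the mono-Mannich salt. The fallback sets out from 1 and comes back at 5, introducing the one-carbon unit at the aldehyde oxidation level, where the new substituent deactivates the ring. Vilsmeier–Haack formylation (POCl3, DMF, EtOAc, 0 °C to rt) should give 2-[(dimethyliminio)methyl]-3,5-dihydroxy-6-propanoylphenolate F6, hydrolysed on aqueous work-up to 2,4,6-trihydroxy-3-propanoylbenzaldehyde F7. Reductive amination of F7 (Me2NH, NaBH(OAc)3, AcOH, THF, 0 °C) through the same iminium F6 should give 5, which enters step 2 in place of 3 without NaOAc.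

**Further compounds**

F1 | step 3 | 3,5-dihydroxy-4,4-dimethyl-2-propanoylcyclohexa-2,5-dien-1-one | CCC(=O)C1=C(O)C(C)(C)C(O)=CC1=O
F2 | step 3 | 2-butanoyl-3,5-dihydroxy-4,4-dimethylcyclohexa-2,5-dien-1-one | CCCC(=O)C1=C(O)C(C)(C)C(O)=CC1=O
F3 | step 3 | 2-[(dimethylamino)methyl]-3,5-dihydroxy-4,4-dimethyl-6-propanoylcyclohexa-2,5-dien-1-one | CCC(=O)C1=C(O)C(C)(C)C(O)=C(CN(C)C)C1=O
F4 | step 3 | 5-hydroxy-6,6-dimethyl-2-methylidene-4-propanoylcyclohex-4-ene-1,3-dione | CCC(=O)C1=C(O)C(C)(C)C(=O)C(=C)C1=O
F5 | step 2 | trimethyl[(2,4,6-trihydroxy-3-propanoylphenyl)methyl]ammonium iodide | CCC(=O)c1c(O)cc(O)c(C[N+](C)(C)C)c1O.[I-]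
F6 | step 1 | 2-[(dimethyliminio)methyl]-3,5-dihydroxy-6-propanoylphenolate | CCC(=O)c1c(O)cc(O)c(C=[N+](C)C)c1[O-]
F7 | step 1 | 2,4,6-trihydroxy-3-propanoylbenzaldehyde | CCC(=O)c1c(O)cc(O)c(C=O)c1O
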